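The route rests on cutting the 5-methylhexahydrofuro[3,2-b]pyran on both flanks of its C6–C7 ethano bridge. C5 (the O4–CH(CH3) carbon) is an acetaldehyde acetal carbon in disguise and C7a an aldehyde carbon, so a cis-vinylene bis-nucleophile can bridge two electrophiles. In one flask, (Z)-2-(trimethylsilyl)vinylmagnesium bromide adds under chelation control to an α-(1-ethoxyethoxy) aldehyde from (S)-3-hydroxybutyrolactone (C7–C7a); the ethoxyethyl 'protecting group' is then ionised and trapped by the vinylsilane (C5–C6, 2,6-cis), and lactonisation gives the cis-fused bicyclic lactone. Its acetate-derived β-keto ester is joined to a cross-metathesis-derived γ-hydroxy enone acid by Michael addition–lactonisation–cyclodehydration; Shiina macrolactonisation closes the ten-membered ring.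

Key step: step 5

Remark: the acetal carbon of the 1-ethoxyethyl group is carried as a mixture of epimers (it becomes sp2 in step 5); (S)-3-hydroxy-γ-butyrolactone, (iodoethynyl)trimethylsilane, (S)-2-hydroxy-1,2,2-triphenylethyl acetate and (R)-γ-valerolactone are taken as catalogue compounds.

Step 1
Reactants: 1 (S)-4-hydroxydihydrofuran-2(3H)-one; 2 ethyl vinyl ether
Product: 3 (4S)-4-(1-ethoxyethoxy)dihydrofuran-2(3H)-one
Conditions: PPTS (5 mol%), CH2Cl2, 0 °C → rt
Reagents that add atoms: none
Why: Acid-catalysed addition of the secondary alcohol to the enol ether (acetalisation) installs the 1-ethoxyethyl acetal whose acetal carbon and methyl group later become C5 and its methyl group of the pyran, without touching the carbinol stereocentre.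

Step 2
Reactants: 3 (4S)-4-(1-ethoxyethoxy)dihydrofuran-2(3H)-one
Product: 4 (3S)-3-(1-ethoxyethoxy)-4-hydroxy-N-methoxy-N-methylbutanamide
Conditions: MeNHOMe·HCl, i-PrMgCl, THF, −20 → 0 °C
Reagents that add atoms: N,O-dimethylhydroxylamine hydrochloride, CNOC.Cl
Why: Aminolysis of the γ-lactone by the chloromagnesium amide (Weinreb amide formation) should be faster at low temperature than β-elimination of the acetal oxygen and frees the primary alcohol without risk of relactonisation.

Step 3
Reactants: 4 (3S)-3-(1-ethoxyethoxy)-4-hydroxy-N-methoxy-N-methylbutanamide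
Product: 5 (3S)-3-(1-ethoxyethoxy)-N-methoxy-N-methyl-4-oxobutanamide
Conditions: SO3·pyridine, DMSO, i-Pr2NEt, CH2Cl2, 0 °C; used crude
Reagents that add atoms: none
Why: Parikh–Doering oxidation gives the aldehyde under non-acidic conditions that should leave the acetal intact and not epimerise the α-alkoxy centre.

Step 4
Reactants: 6 (iodoethynyl)trimethylsilane
Product: 7 (Z)-(2-iodovinyl)trimethylsilane
Conditions: 2-nitrobenzenesulfonohydrazide, Et3N, THF/i-PrOH, rt, dark
Reagents that add atoms: none
Why: Diimide generated from the sulfonyl hydrazide transfers two hydrogens suprafacially to the iodoalkyne (cis-reduction), which should give the Z-iodoalkene without hydrogenolysis of the C–I bond.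

Step 5
Reactants: 5 (3S)-3-(1-ethoxyethoxy)-N-methoxy-N-methyl-4-oxobutanamide; 7 (Z)-(2-iodovinyl)trimethylsilane
Product: 10 (3aS,5R,7aS)-5-methyl-3,3a,5,7a-tetrahydro-2H-furo[3,2-b]pyran-2-one, via syn allylic alkoxide 8 (not isolated), via silyloxy dihydropyran amide 9 (not isolated)
Conditions: 7, t-BuLi (2 equiv), Et2O, −78 °C; MgBr2·OEt2; 5, CH2Cl2, −78 °C; then Me3SiOTf (3 equiv), −78 → −20 °C; then 1 M HCl, THF, rt
Reagents that add atoms: none
Why: Iodine–lithium exchange with retention and transmetalation give the Z-alkenyl Grignard reagent, which adds to the MgBr2-chelated aldehyde (C7–C7a); Me3SiOTf then silylates the alkoxide and ionises the mixed acetal by loss of ethoxytrimethylsilane to an oxocarbenium ion on O4, which the vinylsilane attacks at its silicon-bearing carbon (C5–C6; the β-silyl cation loses silicon to give the ring alkene, which also forestalls a pinacol-type shift), and aqueous acid finally cleaves the silyl ether and lactonises the cis hydroxy amide. The closest known reaction types are the chelation-controlled addition of alkenyl Grignard reagents to α-alkoxy aldehydes and the acetal-initiated, vinylsilane-terminated (silyl-Prins) cyclisation of (Z)-4-silylbut-3-enyl α-alkoxyalkyl ethers to 3,6-dihydro-2H-pyrans, here run in sequence in one flask. The pyran closes in a cationic 6-endo mode (oxocarbenium and vinylsilane π bonds both endocyclic) and the lactone by 5-exo-trig acyl substitution. C7a is set by the five-membered magnesium chelate between the aldehyde and the α-acetal oxygen (attack anti to the CH2 side chain, syn-diol derivative); C5 is set in the chair-like transition state of the E-oxocarbenium ion with methyl and side chain equatorial and the silyloxy group axial (2,6-cis); C3a comes unchanged from 1. The step needs loss of the ethoxy group and not of the whole acetal, six-ring and not five-ring closure, and retention of the Z geometry: any 2-methyl-1,3-dioxolane formed with the neighbouring oxygen should reopen reversibly, closure from the O1-oxocarbenium would be 5-endo and disfavoured, and the Z-vinylsilane holds silicon cis to the chain so that ipso substitution can deliver a ring alkene.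

Step 6
Reactants: 10 (3aS,5R,7aS)-5-methyl-3,3a,5,7a-tetrahydro-2H-furo[3,2-b]pyran-2-one
Product: 11 (3aS,5R,7aS)-5-methylhexahydro-2H-furo[3,2-b]pyran-2-one
Conditions: H2 (1 atm), 5% Rh/Al2O3, EtOAc, rt
Reagents that add atoms: none
Why: Heterogeneous hydrogenation of the cis-disubstituted ring alkene creates no stereocentre, and rhodium on alumina is chosen to keep hydrogenolysis of the two allylic C–O bonds low.

Step 7
Reactants: 11 (3aS,5R,7aS)-5-methylhexahydro-2H-furo[3,2-b]pyran-2-one; 12 methyl acetate
Product: 13 methyl 2-[(3aS,5R,7aS)-2-hydroxy-5-methylhexahydro-2H-furo[3,2-b]pyran-2-yl]acetate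
Conditions: LiN(i-Pr)2, 12, THF, −78 °C; then 11, −78 °C; AcOH quench
Reagents that add atoms: none
Why: Claisen-type addition of the lithium enolate of methyl acetate to the lactone carbonyl at −78 °C should stop at the lactol, which is the ring-closed (hemiketal) form of the γ-hydroxy β-keto ester needed as Michael donor.

Step 8
Reactants: 14 (S)-2-hydroxy-1,2,2-triphenylethyl acetate; 15 acrolein
Product: 16 (S)-2-hydroxy-1,2,2-triphenylethyl (S)-3-hydroxypent-4-enoate
Conditions: LiN(i-Pr)2 (2.2 equiv), THF, −78 → 0 °C; then 15, −100 °C; recrystallisation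
Reagents that add atoms: none
Why: Acetate aldol addition of the doubly lithiated chiral acetate, in which the triphenylglycol unit shields one enolate face so that the (S)-auxiliary should deliver the (S)-carbinol, the diastereomer ratio being upgraded by crystallisation.

Step 9
Reactants: 16 (S)-2-hydroxy-1,2,2-triphenylethyl (S)-3-hydroxypent-4-enoate
Product: 17 (S)-3-hydroxypent-4-enoic acid
Conditions: KOH, MeOH/H2O, rt; then HCl to pH 2
Reagents that add atoms: potassium hydroxide, [K+].[OH-]
Why: Saponification releases the β-hydroxy acid and the recoverable diol auxiliary under conditions mild enough to avoid retro-aldol cleavage or dehydration.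

Step 10
Reactants: 18 (R)-5-methyldihydrofuran-2(3H)-one
Product: 20 (R)-6-hydroxyhept-1-en-3-one, via hydroxy Weinreb amide 19 (not isolated)
Conditions: MeNHOMe·HCl, i-PrMgCl, THF, −20 °C; then CH2=CHMgBr, −20 → 0 °C; inverse quench into cold 1 M HCl
Reagents that add atoms: vinylmagnesium bromide, C=C[Mg]Br
Why: One-flask Weinreb ketone synthesis in which lactone aminolysis is followed by vinyl Grignard addition, the chelated tetrahedral intermediate preventing over-addition and the acidic inverse quench preventing conjugate addition of the released amine; the carbinol centre is not involved.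

Step 11
Reactants: 17 (S)-3-hydroxypent-4-enoic acid; 20 (R)-6-hydroxyhept-1-en-3-one
Product: 21 (3S,4E,9R)-3,9-dihydroxy-6-oxodec-4-enoic acid
Conditions: second-generation Hoveyda–Grubbs catalyst (5 mol%), CH2Cl2, 40 °C; 20 in twofold excess
Reagents that add atoms: none
Why: Olefin cross-metathesis between an allylic alcohol that homodimerises slowly and a vinyl ketone that does not homodimerise should be selective and give the conjugated E-enone, free acid and hydroxyl groups being tolerated by the catalyst.

Step 12
Reactants: 13 methyl 2-[(3aS,5R,7aS)-2-hydroxy-5-methylhexahydro-2H-furo[3,2-b]pyran-2-yl]acetate; 21 (3S,4E,9R)-3,9-dihydroxy-6-oxodec-4-enoic acid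
Product: 23 2-[(2S,3R,4E)-3-[(5R)-5-hydroxy-2-oxohexyl]-4-[(3aS,5R,7aS)-5-methylhexahydro-2H-furo[3,2-b]pyran-2-ylidene]-5-oxooxolan-2-yl]acetic acid, via α-acyl butyrolactone 22 (not isolated)
Conditions: DBU (3 equiv), MeCN, 0 → 40 °C; then TsOH·H2O (3.5 equiv), 4 Å MS, 40 °C
Reagents that add atoms: none
Why: Michael addition of the β-keto ester (ring-opened hemiketal) to the enone and lactonisation by the γ-hydroxyl give the α-acyl butyrolactone, reversible retro-Michael/Michael exchange is expected to funnel the new ring carbon into the trans-4,5-disubstituted (3R) lactone, and acid then cyclodehydrates the γ-hydroxy ketone to the tetrasubstituted alkylidene tetrahydrofuran, whose E geometry (ring oxygen anti to the lactone carbonyl) is the expected thermodynamic one under the equilibrating acidic conditions.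

Step 13
Reactants: 23 2-[(2S,3R,4E)-3-[(5R)-5-hydroxy-2-oxohexyl]-4-[(3aS,5R,7aS)-5-methylhexahydro-2H-furo[3,2-b]pyran-2-ylidene]-5-oxooxolan-2-yl]acetic acid
Product: 24 cordycicadin D
Conditions: 2-methyl-6-nitrobenzoic anhydride, DMAP, CH2Cl2 (1 mM), rt, slow addition of 23
Reagents that add atoms: none
Why: Shiina macrolactonisation, in which the mixed anhydride is transferred by DMAP to the secondary hydroxyl at room temperature under high dilution, should close the ten-membered lactone with retention at the carbinol carbon while keeping β-elimination of the lactone oxygen slow.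

Compound list
1 | (S)-4-hydroxydihydrofuran-2(3H)-one ((S)-3-hydroxy-γ-butyrolactone) | O=C1C[C@H](O)CO1 | starting material
2 | ethyl vinyl ether | C=COCC | starting material
3 | (4S)-4-(1-ethoxyethoxy)dihydrofuran-2(3H)-one (both acetal epimers) | O=C1C[C@H](OC(C)OCC)CO1 | intermediate
4 | (3S)-3-(1-ethoxyethoxy)-4-hydroxy-N-methoxy-N-methylbutanamide | CON(C)C(=O)C[C@@H](CO)OC(C)OCC | intermediate
5 | (3S)-3-(1-ethoxyethoxy)-N-methoxy-N-methyl-4-oxobutanamide | CON(C)C(=O)C[C@@H](C=O)OC(C)OCC | intermediate
6 | (iodoethynyl)trimethylsilane | C[Si](C)(C)C#CI | starting material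
7 | (Z)-(2-iodovinyl)trimethylsilane | C[Si](C)(C)/C=C\I | intermediate
8 | (3S,4S,5Z)-3-(1-ethoxyethoxy)-4-hydroxy-N-methoxy-N-methyl-6-(trimethylsilyl)hex-5-enamide, present as its bromomagnesium alkoxide | CON(C)C(=O)C[C@H](OC(C)OCC)[C@@H](O)/C=C\[Si](C)(C)C | intermediate
9 | N-methoxy-N-methyl-2-[(2S,3S,6R)-6-methyl-3-(trimethylsilyloxy)-3,6-dihydro-2H-pyran-2-yl]acetamide | CON(C)C(=O)C[C@@H]1O[C@H](C)C=C[C@@H]1O[Si](C)(C)C | intermediate
10 | (3aS,5R,7aS)-5-methyl-3,3a,5,7a-tetrahydro-2H-furo[3,2-b]pyran-2-one | O=C1C[C@@H]2O[C@H](C)C=C[C@@H]2O1 | intermediate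
11 | (3aS,5R,7aS)-5-methylhexahydro-2H-furo[3,2-b]pyran-2-one | O=C1C[C@@H]2O[C@H](C)CC[C@@H]2O1 | intermediate
12 | methyl acetate | COC(C)=O | starting material
13 | methyl 2-[(3aS,5R,7aS)-2-hydroxy-5-methylhexahydro-2H-furo[3,2-b]pyran-2-yl]acetate (both anomers; ring form of the γ-hydroxy β-keto ester) | COC(=O)CC1(O)C[C@@H]2O[C@H](C)CC[C@@H]2O1 | intermediate
14 | (S)-2-hydroxy-1,2,2-triphenylethyl acetate | CC(=O)O[C@@H](c1ccccc1)C(O)(c1ccccc1)c1ccccc1 | starting material
15 | acrolein | C=CC=O | starting material
16 | (S)-2-hydroxy-1,2,2-triphenylethyl (S)-3-hydroxypent-4-enoate | C=C[C@@H](O)CC(=O)O[C@@H](c1ccccc1)C(O)(c1ccccc1)c1ccccc1 | intermediate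
17 | (S)-3-hydroxypent-4-enoic acid | C=C[C@@H](O)CC(=O)O | intermediate
18 | (R)-5-methyldihydrofuran-2(3H)-one ((R)-γ-valerolactone) | C[C@@H]1CCC(=O)O1 | starting material
19 | (R)-4-hydroxy-N-methoxy-N-methylpentanamide, present as its magnesium alkoxide | C[C@@H](O)CCC(=O)N(C)OC | intermediate
20 | (R)-6-hydroxyhept-1-en-3-one | C[C@@H](O)CCC(=O)C=C | intermediate
21 | (3S,4E,9R)-3,9-dihydroxy-6-oxodec-4-enoic acid | C[C@@H](O)CCC(=O)/C=C/[C@@H](O)CC(=O)O | intermediate
22 | 2-[(2S,3R)-3-[(5R)-5-hydroxy-2-oxohexyl]-4-{[(2S,3S,6R)-3-hydroxy-6-methyloxan-2-yl]acetyl}-5-oxooxolan-2-yl]acetic acid (epimers at the α-carbon; in equilibrium with its cyclic hemiketal) | C[C@@H](O)CCC(=O)C[C@@H]1C(C(=O)C[C@@H]2O[C@H](C)CC[C@@H]2O)C(=O)O[C@H]1CC(=O)O | intermediate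
23 | 2-[(2S,3R,4E)-3-[(5R)-5-hydroxy-2-oxohexyl]-4-[(3aS,5R,7aS)-5-methylhexahydro-2H-furo[3,2-b]pyran-2-ylidene]-5-oxooxolan-2-yl]acetic acid | C[C@@H](O)CCC(=O)C[C@@H]1/C(=C2/C[C@@H]3O[C@H](C)CC[C@@H]3O2)C(=O)O[C@H]1CC(=O)O | intermediate
24 | cordycicadin D (ten-membered (R)-methyl keto macrolide trans-fused to the butyrolactone, which carries the (E)-(3aS,5R,7aS)-5-methylhexahydro-2H-furo[3,2-b]pyran-2-ylidene group at its α-carbon) | C[C@@H]1CCC(=O)C[C@@H]2/C(=C3/C[C@@H]4O[C@H](C)CC[C@@H]4O3)C(=O)O[C@H]2CC(=O)O1 | target

Total step count: 13. Longest linear sequence: 8 steps (steps 1, 2, 3, 5, 6, 7, 12, 13).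

Steps most likely to fail

Step 5. The telescoped sequence may lose chelation control in the Grignard addition, suffer silyl migration from carbon to oxygen in the Z-γ-silyl allylic alkoxide, or ionise the whole acetal and not only its ethoxy group, so that the pyran does not close cleanly. The fallback sets out from 5 and comes back at 11, building the pyran by C–O bond formation on a chain introduced in one piece. Chelation-controlled addition of but-3-enylmagnesium bromide (MgBr2·OEt2, CH2Cl2, −78 °C) should give (3S,4S)-3-(1-ethoxyethoxy)-4-hydroxy-N-methoxy-N-methyloct-7-enamide F1. TsOH in methanol should remove the acetal and lactonise to (4S,5S)-5-(but-3-en-1-yl)-4-hydroxydihydrofuran-2(3H)-one F2. Intramolecular oxymercuration with Hg(OCOCF3)2 followed by NaBH4 demercuration should close the 2,6-cis pyran and deliver 11.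

Step 12. Base-induced isomerisation of the open-chain γ-hydroxy enone, interference by the free carboxylate, incomplete funnelling to the trans lactone, or competing cyclodehydration of the 5-hydroxy-2-oxohexyl chain under acid may erode the cascade.

Step 13. Oligomerisation and β-elimination of the activated β-acyloxy acid (opening of the butyrolactone) may compete with closure of the ten-membered ring. The fallback sets out from 17 and 13 and comes back at 24; it activates the alcohol and not the acid, and closes the ring with inversion. Commercial (S)-γ-valerolactone, treated as in step 10, should give (S)-6-hydroxyhept-1-en-3-one F3. Cross-metathesis with 17 as in step 11 should give (3S,4E,9S)-3,9-dihydroxy-6-oxodec-4-enoic acid F4. The step 12 cascade with 13 should give 2-[(2S,3R,4E)-3-[(5S)-5-hydroxy-2-oxohexyl]-4-[(3aS,5R,7aS)-5-methylhexahydro-2H-furo[3,2-b]pyran-2-ylidene]-5-oxooxolan-2-yl]acetic acid F5. Mitsunobu macrolactonisation (PPh3, DIAD, toluene, high dilution) should then give 24 with inversion at the carbinol carbon.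

Further compounds
F1 | step 5 | (3S,4S)-3-(1-ethoxyethoxy)-4-hydroxy-N-methoxy-N-methyloct-7-enamide | CON(C)C(=O)C[C@H](OC(C)OCC)[C@@H](O)CCC=C
F2 | step 5 | (4S,5S)-5-(but-3-en-1-yl)-4-hydroxydihydrofuran-2(3H)-one | O=C1C[C@H](O)[C@H](CCC=C)O1
F3 | step 13 | (S)-6-hydroxyhept-1-en-3-one | C[C@H](O)CCC(=O)C=C
F4 | step 13 | (3S,4E,9S)-3,9-dihydroxy-6-oxodec-4-enoic acid | C[C@H](O)CCC(=O)/C=C/[C@@H](O)CC(=O)O
F5 | step 13 | 2-[(2S,3R,4E)-3-[(5S)-5-hydroxy-2-oxohexyl]-4-[(3aS,5R,7aS)-5-methylhexahydro-2H-furo[3,2-b]pyran-2-ylidene]-5-oxooxolan-2-yl]acetic acid | C[C@H](O)CCC(=O)C[C@@H]1/C(=C2/C[C@@H]3O[C@H](C)CC[C@@H]3O2)C(=O)O[C@H]1CC(=O)O
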